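**Plan**

- Cuts (retrosynthesis): first the benzyl C–C bond at C4 of the oxolane (aryl Grignard + spiro-epoxide) and the epoxide oxygen (4-methylene oxolane); then ring bond O1–C5 (2-methylene-1,4-diol from a cis α-methylene lactone) and C2–C3 (anti-aldol on the C5' aldehyde); then C5'–CHO (aryl triflate); last the benzo ring at C3a'–C4', C4'–C5', C6'–C7' and C7'–C7a'.
- Enabling feature: the benzo ring (ring C: C3a', C4'–H, C5'–carbon, C6'–H, C7'–OMe, C7a'–O) is a 1,3-dioxygenated benzene fused to a furan through C7a'–O. A 3-furylketene and a silyl ynol ether write exactly this pattern, with the C5' oxygen serving as a masked leaving group.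
- Forward order: purchased furan → ring E at C2' → diazo ketone → benzo ring C (step 7) → ring D reduced to the cis-dihydrofuran → C5' aldehyde → γ-lactone by aldol → oxolane ring B by Mitsunobu closure → ring A joined by epoxide opening → deprotection.
- Stereochemistry: C2'/C3' from a syn, ligand-controlled hydrogenation of the flat furan ring; C2/C3 from an auxiliary-controlled anti-aldol; C4 from epoxidation of the exocyclic alkene anti to the two cis substituents, then SN2 opening at CH2.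

Key step: step 7

Remark: the target SMILES is read as a cis-(2'R,3'R)-dihydrobenzofuran and an oxolane with aryl, CH2OH and benzyl all cis and OH trans to CH2OH. With the working locants O1, C2 (aryl), C3 (CH2OH), C4 (OH, benzyl), C5 this is (2R,3R,4S), which equals (5R,4R,3S) in the oxolan-3-ol names of the compound list. Primed locants are benzofuran locants.

Abbreviation: ArD = (2R,3R)-2-(4-benzyloxy-3-methoxyphenyl)-3-[(tert-butyldimethylsilyloxy)methyl]-7-methoxy-2,3-dihydrobenzofuran-5-yl.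

**Route**

Step 1
Reactants: 1 4-bromo-2-methoxyphenol
Product: 2 1-(benzyloxy)-4-bromo-2-methoxybenzene
Conditions: BnBr, K2CO3, acetone, reflux
Reagents that add atoms: benzyl bromide, BrCc1ccccc1
Why: Williamson ether synthesis on the phenoxide; the benzyl ether is inert to the bases, hydrides and organometallics used later and leaves by hydrogenolysis at the end.

Step 2
Reactants: 3 dimethyl furan-3,4-dicarboxylate (3 equiv); 2 1-(benzyloxy)-4-bromo-2-methoxybenzene
Product: 4 dimethyl 2-(4-benzyloxy-3-methoxyphenyl)furan-3,4-dicarboxylate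
Conditions: Pd(OAc)2 (5 mol%), PCy3·HBF4 (10 mol%), PivOH (30 mol%), K2CO3, DMA, 100 °C
Reagents that add atoms: none
Why: Palladium-catalysed direct C–H arylation (concerted metalation–deprotonation) at the acidic furan α-position next to an ester; both α-positions of 3 are equivalent and the excess of 3 suppresses a second arylation.

Step 3
Reactants: 4 dimethyl 2-(4-benzyloxy-3-methoxyphenyl)furan-3,4-dicarboxylate
Product: 5 5-(4-benzyloxy-3-methoxyphenyl)-4-(methoxycarbonyl)furan-3-carboxylic acid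
Conditions: LiOH·H2O (1.05 equiv), THF–H2O, 0 °C → rt; HCl aq
Reagents that add atoms: lithium hydroxide, [Li+].[OH-]
Why: Saponification stops at the mono-acid because the carboxylate deactivates the second ester, and the furan C4 ester (flanked only by C5–H) should be attacked faster than the C3 ester, which is shielded by the ortho aryl group.

Step 4
Reactants: 5 5-(4-benzyloxy-3-methoxyphenyl)-4-(methoxycarbonyl)furan-3-carboxylic acid
Product: 7 methyl 2-(4-benzyloxy-3-methoxyphenyl)-4-(diazoacetyl)furan-3-carboxylate, via acid chloride 6 (not isolated)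
Conditions: (COCl)2, DMF (cat.), CH2Cl2, 0 °C → rt, evaporate; CH2N2, Et3N, Et2O–THF, 0 °C
Reagents that add atoms: diazomethane, C=[N+]=[N-]
Why: Acylation of diazomethane by a non-enolisable heteroaroyl chloride (first stage of the Arndt–Eistert sequence); Et3N takes up HCl so that no chloromethyl ketone forms.

Step 5
Reactants: 8 ethynyltrimethylsilane
Product: 11 triisopropyl{[(trimethylsilyl)ethynyl]oxy}silane, via lithium acetylide 9 (not isolated), via lithium ynolate 10 (not isolated)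
Conditions: n-BuLi, THF, −78 °C; t-BuOOLi (from t-BuOOH and LiN(SiMe3)2), −78 → 0 °C; i-Pr3SiOTf, −78 °C → rt
Reagents that add atoms: lithium tert-butyl peroxide, [Li+].[O-]OC(C)(C)C; triisopropylsilyl triflate, CC(C)[Si](OS(=O)(=O)C(F)(F)F)(C(C)C)C(C)C
Why: Electrophilic oxygen transfer from the lithium peroxide to the acetylide gives the ynolate, which the bulky, hard silyl triflate should trap on oxygen (ynolate O-silylation) and not on carbon.

Step 6
Reactants: 11 triisopropyl{[(trimethylsilyl)ethynyl]oxy}silane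
Product: 12 (triisopropylsilyloxy)acetylene
Conditions: K2CO3 (cat.), MeOH, 0 °C
Reagents that add atoms: none
Why: Methoxide-induced protodesilylation of an alkynylsilane; attack goes to the unhindered SiMe3 group while the hindered O–Si(i-Pr)3 bond is kept.

Step 7
Reactants: 7 methyl 2-(4-benzyloxy-3-methoxyphenyl)-4-(diazoacetyl)furan-3-carboxylate; 12 (triisopropylsilyloxy)acetylene (2 equiv)
Product: 17 methyl 2-(4-benzyloxy-3-methoxyphenyl)-7-hydroxy-5-(triisopropylsilyloxy)benzofuran-3-carboxylate, via furylketene 13 (not isolated), via cyclobutenone 14 (not isolated), via dienylketene 15 (not isolated), via cyclohexadienone 16 (not isolated)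
Conditions: hν (254 nm, Vycor), ClCH2CH2Cl, rt; then 80 °C
Reagents that add atoms: none
Why: Light expels N2 from 7 and the furyl group shifts to the carbene carbon (Wolff rearrangement, bond C3a'–C4') to give furylketene 13, which adds ynol ether 12 in a (2+2) cycloaddition: the nucleophilic CH carbon of 12 bonds to the ketene carbonyl carbon (C6'–C7') and the oxygen-bearing carbon to the ketene α-carbon (C4'–C5'), giving cyclobutenone 14. Warming opens 14 by a 4-electron conrotatory electrocyclic ring opening to dienylketene 15, whose 6-electron disrotatory electrocyclisation onto the free furan α-carbon (C7'–C7a') gives cyclohexadienone 16, and tautomerisation gives phenol 17. The closest known reaction type is the photochemical, second-generation Danheiser benzannulation of aryl and heteroaryl α-diazo ketones with siloxyalkynes. The one ring that remains is the six-membered benzo ring, closed by the 6π electrocyclisation; the four-membered ring is transient. No stereocentre is formed. Regiocontrol is needed twice: the polarisation of the ynol ether puts the silyloxy group at C5' and the phenol at C7', and the C3 ester blocks the other ortho position of the furan so that only closure at the C5–H carbon can end in an aromatic ring.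

Step 8
Reactants: 17 methyl 2-(4-benzyloxy-3-methoxyphenyl)-7-hydroxy-5-(triisopropylsilyloxy)benzofuran-3-carboxylate
Product: 18 methyl 2-(4-benzyloxy-3-methoxyphenyl)-7-methoxy-5-(triisopropylsilyloxy)benzofuran-3-carboxylate
Conditions: MeI, K2CO3, acetone, 40 °C
Reagents that add atoms: iodomethane, CI
Why: Williamson O-methylation of the free C7' phenoxide; the hindered aryl silyl ether is inert to carbonate in an aprotic solvent.

Step 9
Reactants: 18 methyl 2-(4-benzyloxy-3-methoxyphenyl)-7-methoxy-5-(triisopropylsilyloxy)benzofuran-3-carboxylate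
Product: 19 methyl (2R,3S)-2-(4-benzyloxy-3-methoxyphenyl)-7-methoxy-5-(triisopropylsilyloxy)-2,3-dihydrobenzofuran-3-carboxylate
Conditions: Ru(cod)(2-methylallyl)2 (5 mol%), SINpEt·HBF4 (10 mol%, whichever enantiomer leads to the 2R,3S ester), KOt-Bu, hexane, 70 °C; then H2 (100 bar), toluene, 40 °C
Reagents that add atoms: none
Why: Proposed new method: a chiral ruthenium–NHC hydride (C2-symmetric ligand precursor 1,3-bis[1-(1-naphthyl)ethyl]imidazolinium tetrafluoroborate) should add H2 in syn fashion across the ester-conjugated C2'=C3' bond from one face of the flat ring, which gives the 2,3-cis ester directly and sets both stereocentres (2R, 3S) under ligand control; the closest known reaction type is the Ru–NHC-catalysed enantioselective hydrogenation of 2-aryl- and 2-alkylbenzofurans, which has not been shown for 2,3-disubstituted benzofuran-3-carboxylates.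

Step 10
Reactants: 19 methyl (2R,3S)-2-(4-benzyloxy-3-methoxyphenyl)-7-methoxy-5-(triisopropylsilyloxy)-2,3-dihydrobenzofuran-3-carboxylate
Product: 20 [(2R,3R)-2-(4-benzyloxy-3-methoxyphenyl)-7-methoxy-5-(triisopropylsilyloxy)-2,3-dihydrobenzofuran-3-yl]methanol
Conditions: i-Bu2AlH (2.5 equiv), CH2Cl2, −78 → 0 °C; KNaC4H4O6 aq
Reagents that add atoms: none
Why: Hydride reduction of the ester to the primary alcohol at low temperature removes the acidic C3'–H before any base can epimerise the cis ester to the trans isomer.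

Step 11
Reactants: 20 [(2R,3R)-2-(4-benzyloxy-3-methoxyphenyl)-7-methoxy-5-(triisopropylsilyloxy)-2,3-dihydrobenzofuran-3-yl]methanol
Product: 22 (2R,3R)-2-(4-benzyloxy-3-methoxyphenyl)-3-(hydroxymethyl)-7-methoxy-2,3-dihydrobenzofuran-5-yl trifluoromethanesulfonate, via ammonium phenoxide 21 (not isolated)
Conditions: Bu4NF (1.05 equiv), THF, 0 °C; then PhNTf2, 0 °C → rt
Reagents that add atoms: N-phenylbis(trifluoromethanesulfonimide), O=S(=O)(N(c1ccccc1)S(=O)(=O)C(F)(F)F)C(F)(F)F
Why: Fluoride cleaves the aryl O–Si bond and the phenoxide is sulfonylated in the same flask by the mild triflimide (aryl triflate formation), which leaves the neutral primary alcohol alone.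

Step 12
Reactants: 22 (2R,3R)-2-(4-benzyloxy-3-methoxyphenyl)-3-(hydroxymethyl)-7-methoxy-2,3-dihydrobenzofuran-5-yl trifluoromethanesulfonate
Product: 23 (2R,3R)-2-(4-benzyloxy-3-methoxyphenyl)-3-[(tert-butyldimethylsilyloxy)methyl]-7-methoxy-2,3-dihydrobenzofuran-5-yl trifluoromethanesulfonate
Conditions: TBSCl, imidazole, CH2Cl2, rt
Reagents that add atoms: tert-butyldimethylsilyl chloride, CC(C)(C)[Si](C)(C)Cl
Why: Standard silylation of a primary alcohol; the silyl ether should survive every step up to the fluoride treatment in step 24.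

Step 13
Reactants: 23 (2R,3R)-2-(4-benzyloxy-3-methoxyphenyl)-3-[(tert-butyldimethylsilyloxy)methyl]-7-methoxy-2,3-dihydrobenzofuran-5-yl trifluoromethanesulfonate
Product: 24 (2R,3R)-2-(4-benzyloxy-3-methoxyphenyl)-3-[(tert-butyldimethylsilyloxy)methyl]-7-methoxy-2,3-dihydrobenzofuran-5-carbaldehyde
Conditions: Pd(OAc)2 (5 mol%), dppp (5 mol%), CO (1 atm), Et3SiH, Et3N, DMF, 70 °C
Reagents that add atoms: carbon monoxide, [C-]#[O+]
Why: Reductive carbonylation of an aryl triflate: oxidative addition to zerovalent palladium, CO insertion and hydride transfer from the silane to the acylpalladium give the aryl aldehyde.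

Step 14
Reactants: 25 (R)-4-benzyloxazolidin-2-one; 26 methyl 4-chloro-4-oxobutanoate
Product: 27 methyl 4-[(R)-4-benzyl-2-oxooxazolidin-3-yl]-4-oxobutanoate
Conditions: Et3N, DMAP (cat.), CH2Cl2, 0 °C → rt
Reagents that add atoms: none
Why: N-Acylation of the oxazolidinone by an acid chloride under nucleophilic catalysis gives the chiral imide for the aldol step.

Step 15
Reactants: 24 (2R,3R)-2-(4-benzyloxy-3-methoxyphenyl)-3-[(tert-butyldimethylsilyloxy)methyl]-7-methoxy-2,3-dihydrobenzofuran-5-carbaldehyde; 27 methyl 4-[(R)-4-benzyl-2-oxooxazolidin-3-yl]-4-oxobutanoate (1.5 equiv)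
Product: 30 (R)-4-benzyl-3-[(2R,3S)-2-ArD-5-oxotetrahydrofuran-3-carbonyl]oxazolidin-2-one, via silyl aldol adduct 28 (not isolated), via hydroxy ester 29 (not isolated)
Conditions: MgCl2 (20 mol%), Et3N, Me3SiCl, EtOAc, rt; then PPTS, MeOH, 0 °C; then PPTS (cat.), toluene, 50 °C
Reagents that add atoms: none
Why: Magnesium halide-catalysed direct anti-aldol reaction of a chiral N-acyloxazolidinone with an aromatic aldehyde (anti variant of the Evans aldol): the chelated Z-enolate is attacked on the face away from the benzyl group of the (R)-auxiliary, which sets the future C3 (S in the adduct) and, through the anti relationship, the carbinol carbon C2 (R), and mild acid then removes the silyl group and closes the γ-lactone, in which aryl and acyl groups are cis.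

Step 16
Reactants: 30 (R)-4-benzyl-3-[(2R,3S)-2-ArD-5-oxotetrahydrofuran-3-carbonyl]oxazolidin-2-one
Product: 31 (2R,3S)-2-ArD-5-oxotetrahydrofuran-3-carboxylic acid
Conditions: LiOH, H2O2, THF–H2O, 0 °C; Na2SO3 aq; HCl aq
Reagents that add atoms: hydrogen peroxide, OO
Why: Hydroperoxide attacks the exocyclic imide carbonyl selectively (standard cleavage of the auxiliary, which is recovered), and any lactone opened on the way closes again on acidification.

Step 17
Reactants: 31 (2R,3S)-2-ArD-5-oxotetrahydrofuran-3-carboxylic acid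
Product: 32 (4R,5R)-5-ArD-4-(hydroxymethyl)dihydrofuran-2(3H)-one
Conditions: BH3·SMe2, THF, 0 °C → rt; MeOH
Reagents that add atoms: none
Why: Borane reduces a carboxylic acid much faster than a lactone, so only the acid becomes the primary alcohol.

Step 18
Reactants: 32 (4R,5R)-5-ArD-4-(hydroxymethyl)dihydrofuran-2(3H)-one
Product: 33 (4R,5R)-5-ArD-4-[(tert-butyldimethylsilyloxy)methyl]dihydrofuran-2(3H)-one
Conditions: TBSCl, imidazole, CH2Cl2, 0 °C
Reagents that add atoms: tert-butyldimethylsilyl chloride, CC(C)(C)[Si](C)(C)Cl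
Why: Silylation under nearly neutral conditions caps the primary alcohol before it can attack the lactone carbonyl and translactonise.

Step 19
Reactants: 33 (4R,5R)-5-ArD-4-[(tert-butyldimethylsilyloxy)methyl]dihydrofuran-2(3H)-one
Product: 35 (4R,5R)-5-ArD-4-[(tert-butyldimethylsilyloxy)methyl]-3-methylenedihydrofuran-2(3H)-one, via formyl lactone enolate 34 (not isolated)
Conditions: NaH, HCO2Et, THF, 0 °C → rt; then (CH2O)n, 65 °C
Reagents that add atoms: formaldehyde (as paraformaldehyde), C=O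
Why: Claisen formylation of the lactone, aldol addition of the formyl enolate to formaldehyde and loss of formate is a standard α-methylenation of γ-butyrolactones; the two ring stereocentres are not acidic and are untouched.

Step 20
Reactants: 35 (4R,5R)-5-ArD-4-[(tert-butyldimethylsilyloxy)methyl]-3-methylenedihydrofuran-2(3H)-one
Product: 36 (1R,2R)-1-ArD-2-[(tert-butyldimethylsilyloxy)methyl]-3-methylenebutane-1,4-diol
Conditions: i-Bu2AlH (4 equiv), CH2Cl2, −78 → 0 °C; KNaC4H4O6 aq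
Reagents that add atoms: none
Why: 1,2-Reduction of the α-methylene lactone by the aluminium hydride gives the 2-methylene-1,4-diol without conjugate reduction.

Step 21
Reactants: 36 (1R,2R)-1-ArD-2-[(tert-butyldimethylsilyloxy)methyl]-3-methylenebutane-1,4-diol
Product: 37 tert-butyl{[(2R,3R)-2-ArD-4-methylenetetrahydrofuran-3-yl]methoxy}dimethylsilane
Conditions: PPh3, DIAD, THF, 0 °C → rt
Reagents that add atoms: none
Why: Mitsunobu cyclodehydration: the unhindered allylic primary alcohol is activated as the oxyphosphonium ion and displaced (5-exo-tet) by the benzylic oxygen, so C2 keeps its configuration and the 2,3-cis oxolane forms under kinetic control.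

Step 22
Reactants: 37 tert-butyl{[(2R,3R)-2-ArD-4-methylenetetrahydrofuran-3-yl]methoxy}dimethylsilane
Product: 38 (3R,6R,7R)-6-ArD-7-[(tert-butyldimethylsilyloxy)methyl]-1,5-dioxaspiro[2.4]heptane
Conditions: mCPBA, NaHCO3, CH2Cl2, 0 °C
Reagents that add atoms: 3-chloroperbenzoic acid, OOC(=O)c1cccc(Cl)c1
Why: Prilezhaev epoxidation of the exocyclic alkene from the ring face opposite to the cis aryl and silyloxymethyl groups puts the epoxide oxygen trans to the C3 substituent and so sets the configuration of C4.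

Step 23
Reactants: 38 (3R,6R,7R)-6-ArD-7-[(tert-butyldimethylsilyloxy)methyl]-1,5-dioxaspiro[2.4]heptane; 2 1-(benzyloxy)-4-bromo-2-methoxybenzene
Product: 40 (3S,4R,5R)-5-ArD-3-(4-benzyloxy-3-methoxybenzyl)-4-[(tert-butyldimethylsilyloxy)methyl]tetrahydrofuran-3-ol, via arylmagnesium bromide 39 (not isolated)
Conditions: 2, Mg, THF, 40 °C; then CuI (10 mol%), 38, THF, −30 → 0 °C; NH4Cl aq
Reagents that add atoms: none
Why: Copper-catalysed SN2 opening of the 2,2-disubstituted epoxide at its CH2 terminus by the aryl Grignard reagent builds the benzyl group; the C4–O bond is not touched, so the tertiary carbinol keeps the configuration set in step 22.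

Step 24
Reactants: 40 (3S,4R,5R)-5-ArD-3-(4-benzyloxy-3-methoxybenzyl)-4-[(tert-butyldimethylsilyloxy)methyl]tetrahydrofuran-3-ol
Product: 41 (3S,4R,5R)-3-(4-benzyloxy-3-methoxybenzyl)-5-[(2R,3R)-2-(4-benzyloxy-3-methoxyphenyl)-3-(hydroxymethyl)-7-methoxy-2,3-dihydrobenzofuran-5-yl]-4-(hydroxymethyl)tetrahydrofuran-3-ol
Conditions: Bu4NF, THF, 0 °C → rt; NH4Cl aq
Reagents that add atoms: none
Why: Fluoride-mediated desilylation cleaves both primary silyl ethers; benzyl ethers and the tertiary alcohol are inert.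

Step 25
Reactants: 41 (3S,4R,5R)-3-(4-benzyloxy-3-methoxybenzyl)-5-[(2R,3R)-2-(4-benzyloxy-3-methoxyphenyl)-3-(hydroxymethyl)-7-methoxy-2,3-dihydrobenzofuran-5-yl]-4-(hydroxymethyl)tetrahydrofuran-3-ol
Product: 42 (3S,4R,5R)-3-(4-hydroxy-3-methoxybenzyl)-5-[(2R,3R)-2-(4-hydroxy-3-methoxyphenyl)-3-(hydroxymethyl)-7-methoxy-2,3-dihydrobenzofuran-5-yl]-4-(hydroxymethyl)tetrahydrofuran-3-ol (CNP0284796.1)
Conditions: H2 (1 atm), Pd/C (10%), EtOAc–MeOH, rt, stopped after uptake of 2 equiv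
Reagents that add atoms: none
Why: Hydrogenolysis of the two aryl benzyl ethers over palladium should be much faster than cleavage of the benzylic ring C–O bonds, so brief exposure under neutral conditions frees both phenols without opening either oxygen ring.

**Compound list**

1 | 4-bromo-2-methoxyphenol | COc1cc(Br)ccc1O | starting material
2 | 1-(benzyloxy)-4-bromo-2-methoxybenzene | COc1cc(Br)ccc1OCc1ccccc1 | intermediate
3 | dimethyl furan-3,4-dicarboxylate | COC(=O)c1cocc1C(=O)OC | starting material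
4 | dimethyl 2-(4-benzyloxy-3-methoxyphenyl)furan-3,4-dicarboxylate | COC(=O)c1coc(-c2ccc(OCc3ccccc3)c(OC)c2)c1C(=O)OC | intermediate
5 | 5-(4-benzyloxy-3-methoxyphenyl)-4-(methoxycarbonyl)furan-3-carboxylic acid | OC(=O)c1coc(-c2ccc(OCc3ccccc3)c(OC)c2)c1C(=O)OC | intermediate
6 | methyl 2-(4-benzyloxy-3-methoxyphenyl)-4-(chlorocarbonyl)furan-3-carboxylate | ClC(=O)c1coc(-c2ccc(OCc3ccccc3)c(OC)c2)c1C(=O)OC | intermediate (not isolated)
7 | methyl 2-(4-benzyloxy-3-methoxyphenyl)-4-(diazoacetyl)furan-3-carboxylate | COC(=O)c1c(C(=O)C=[N+]=[N-])coc1-c1ccc(OCc2ccccc2)c(OC)c1 | intermediate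
8 | ethynyltrimethylsilane | C#C[Si](C)(C)C | starting material
9 | lithium (trimethylsilyl)acetylide | [Li]C#C[Si](C)(C)C | intermediate (not isolated)
10 | lithium 2-(trimethylsilyl)ethynolate | [Li]OC#C[Si](C)(C)C | intermediate (not isolated)
11 | triisopropyl{[(trimethylsilyl)ethynyl]oxy}silane | C[Si](C)(C)C#CO[Si](C(C)C)(C(C)C)C(C)C | intermediate
12 | (triisopropylsilyloxy)acetylene | C#CO[Si](C(C)C)(C(C)C)C(C)C | intermediate
13 | methyl 2-(4-benzyloxy-3-methoxyphenyl)-4-(2-oxoethenyl)furan-3-carboxylate (furylketene) | COC(=O)c1c(C=C=O)coc1-c1ccc(OCc2ccccc2)c(OC)c1 | intermediate (not isolated)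
14 | methyl 2-(4-benzyloxy-3-methoxyphenyl)-4-[4-oxo-2-(triisopropylsilyloxy)cyclobut-2-en-1-yl]furan-3-carboxylate | COC(=O)c1c(C2C(=O)C=C2O[Si](C(C)C)(C(C)C)C(C)C)coc1-c1ccc(OCc2ccccc2)c(OC)c1 | intermediate (not isolated)
15 | methyl 2-(4-benzyloxy-3-methoxyphenyl)-4-[(1E)-4-oxo-2-(triisopropylsilyloxy)buta-1,3-dien-1-yl]furan-3-carboxylate (dienylketene) | COC(=O)c1c(/C=C(\C=C=O)O[Si](C(C)C)(C(C)C)C(C)C)coc1-c1ccc(OCc2ccccc2)c(OC)c1 | intermediate (not isolated)
16 | methyl 2-(4-benzyloxy-3-methoxyphenyl)-7-oxo-5-(triisopropylsilyloxy)-7,7a-dihydrobenzofuran-3-carboxylate | COC(=O)C1=C(c2ccc(OCc3ccccc3)c(OC)c2)OC2C1=CC(O[Si](C(C)C)(C(C)C)C(C)C)=CC2=O | intermediate (not isolated)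
17 | methyl 2-(4-benzyloxy-3-methoxyphenyl)-7-hydroxy-5-(triisopropylsilyloxy)benzofuran-3-carboxylate | COC(=O)c1c(-c2ccc(OCc3ccccc3)c(OC)c2)oc2c(O)cc(O[Si](C(C)C)(C(C)C)C(C)C)cc12 | intermediate
18 | methyl 2-(4-benzyloxy-3-methoxyphenyl)-7-methoxy-5-(triisopropylsilyloxy)benzofuran-3-carboxylate | COC(=O)c1c(-c2ccc(OCc3ccccc3)c(OC)c2)oc2c(OC)cc(O[Si](C(C)C)(C(C)C)C(C)C)cc12 | intermediate
19 | methyl (2R,3S)-2-(4-benzyloxy-3-methoxyphenyl)-7-methoxy-5-(triisopropylsilyloxy)-2,3-dihydrobenzofuran-3-carboxylate (2,3-cis) | CC(C)[Si](C(C)C)(C(C)C)Oc1cc(OC)c2c(c1)[C@H](C(=O)OC)[C@H](c1ccc(OCc3ccccc3)c(OC)c1)O2 | intermediate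
20 | [(2R,3R)-2-(4-benzyloxy-3-methoxyphenyl)-7-methoxy-5-(triisopropylsilyloxy)-2,3-dihydrobenzofuran-3-yl]methanol | CC(C)[Si](C(C)C)(C(C)C)Oc1cc(OC)c2c(c1)[C@H](CO)[C@H](c1ccc(OCc3ccccc3)c(OC)c1)O2 | intermediate
21 | tetrabutylammonium (2R,3R)-2-(4-benzyloxy-3-methoxyphenyl)-3-(hydroxymethyl)-7-methoxy-2,3-dihydrobenzofuran-5-olate | [O-]c1cc(OC)c2c(c1)[C@H](CO)[C@H](c1ccc(OCc3ccccc3)c(OC)c1)O2.CCCC[N+](CCCC)(CCCC)CCCC | intermediate (not isolated)
22 | (2R,3R)-2-(4-benzyloxy-3-methoxyphenyl)-3-(hydroxymethyl)-7-methoxy-2,3-dihydrobenzofuran-5-yl trifluoromethanesulfonate | FC(F)(F)S(=O)(=O)Oc1cc(OC)c2c(c1)[C@H](CO)[C@H](c1ccc(OCc3ccccc3)c(OC)c1)O2 | intermediate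
23 | (2R,3R)-2-(4-benzyloxy-3-methoxyphenyl)-3-[(tert-butyldimethylsilyloxy)methyl]-7-methoxy-2,3-dihydrobenzofuran-5-yl trifluoromethanesulfonate | FC(F)(F)S(=O)(=O)Oc1cc(OC)c2c(c1)[C@H](CO[Si](C)(C)C(C)(C)C)[C@H](c1ccc(OCc3ccccc3)c(OC)c1)O2 | intermediate
24 | (2R,3R)-2-(4-benzyloxy-3-methoxyphenyl)-3-[(tert-butyldimethylsilyloxy)methyl]-7-methoxy-2,3-dihydrobenzofuran-5-carbaldehyde (ArD–CHO) | O=Cc1cc(OC)c2c(c1)[C@H](CO[Si](C)(C)C(C)(C)C)[C@H](c1ccc(OCc3ccccc3)c(OC)c1)O2 | intermediate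
25 | (R)-4-benzyloxazolidin-2-one | O=C1N[C@H](Cc2ccccc2)CO1 | starting material
26 | methyl 4-chloro-4-oxobutanoate | COC(=O)CCC(=O)Cl | starting material
27 | methyl 4-[(R)-4-benzyl-2-oxooxazolidin-3-yl]-4-oxobutanoate | COC(=O)CCC(=O)N1C(=O)OC[C@H]1Cc1ccccc1 | intermediate
28 | methyl (3S,4R)-4-ArD-3-[(R)-4-benzyl-2-oxooxazolidine-3-carbonyl]-4-(trimethylsilyloxy)butanoate | C[Si](C)(C)O[C@@H](c3cc(OC)c4c(c3)[C@H](CO[Si](C)(C)C(C)(C)C)[C@H](c3ccc(OCc5ccccc5)c(OC)c3)O4)[C@H](CC(=O)OC)C(=O)N1C(=O)OC[C@H]1Cc1ccccc1 | intermediate (not isolated)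
29 | methyl (3S,4R)-4-ArD-3-[(R)-4-benzyl-2-oxooxazolidine-3-carbonyl]-4-hydroxybutanoate | O[C@@H](c3cc(OC)c4c(c3)[C@H](CO[Si](C)(C)C(C)(C)C)[C@H](c3ccc(OCc5ccccc5)c(OC)c3)O4)[C@H](CC(=O)OC)C(=O)N1C(=O)OC[C@H]1Cc1ccccc1 | intermediate (not isolated)
30 | (R)-4-benzyl-3-[(2R,3S)-2-ArD-5-oxotetrahydrofuran-3-carbonyl]oxazolidin-2-one | O1[C@@H](c3cc(OC)c4c(c3)[C@H](CO[Si](C)(C)C(C)(C)C)[C@H](c3ccc(OCc5ccccc5)c(OC)c3)O4)[C@H](CC1=O)C(=O)N2C(=O)OC[C@H]2Cc2ccccc2 | intermediate
31 | (2R,3S)-2-ArD-5-oxotetrahydrofuran-3-carboxylic acid | O1[C@@H](c3cc(OC)c4c(c3)[C@H](CO[Si](C)(C)C(C)(C)C)[C@H](c3ccc(OCc5ccccc5)c(OC)c3)O4)[C@H](CC1=O)C(=O)O | intermediate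
32 | (4R,5R)-5-ArD-4-(hydroxymethyl)dihydrofuran-2(3H)-one | O1[C@@H](c3cc(OC)c4c(c3)[C@H](CO[Si](C)(C)C(C)(C)C)[C@H](c3ccc(OCc5ccccc5)c(OC)c3)O4)[C@H](CC1=O)CO | intermediate
33 | (4R,5R)-5-ArD-4-[(tert-butyldimethylsilyloxy)methyl]dihydrofuran-2(3H)-one | O1[C@@H](c3cc(OC)c4c(c3)[C@H](CO[Si](C)(C)C(C)(C)C)[C@H](c3ccc(OCc5ccccc5)c(OC)c3)O4)[C@H](CC1=O)CO[Si](C)(C)C(C)(C)C | intermediate
34 | sodium enolate of (4R,5R)-5-ArD-4-[(tert-butyldimethylsilyloxy)methyl]-3-formyldihydrofuran-2(3H)-one | O1[C@@H](c3cc(OC)c4c(c3)[C@H](CO[Si](C)(C)C(C)(C)C)[C@H](c3ccc(OCc5ccccc5)c(OC)c3)O4)[C@H](C(=C[O-])C1=O)CO[Si](C)(C)C(C)(C)C.[Na+] | intermediate (not isolated)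
35 | (4R,5R)-5-ArD-4-[(tert-butyldimethylsilyloxy)methyl]-3-methylenedihydrofuran-2(3H)-one | O1[C@@H](c3cc(OC)c4c(c3)[C@H](CO[Si](C)(C)C(C)(C)C)[C@H](c3ccc(OCc5ccccc5)c(OC)c3)O4)[C@H](C(=C)C1=O)CO[Si](C)(C)C(C)(C)C | intermediate
36 | (1R,2R)-1-ArD-2-[(tert-butyldimethylsilyloxy)methyl]-3-methylenebutane-1,4-diol | O[C@@H](c3cc(OC)c4c(c3)[C@H](CO[Si](C)(C)C(C)(C)C)[C@H](c3ccc(OCc5ccccc5)c(OC)c3)O4)[C@H](C(=C)CO)CO[Si](C)(C)C(C)(C)C | intermediate
37 | tert-butyl{[(2R,3R)-2-ArD-4-methylenetetrahydrofuran-3-yl]methoxy}dimethylsilane | O1[C@@H](c3cc(OC)c4c(c3)[C@H](CO[Si](C)(C)C(C)(C)C)[C@H](c3ccc(OCc5ccccc5)c(OC)c3)O4)[C@H](C(=C)C1)CO[Si](C)(C)C(C)(C)C | intermediate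
38 | (3R,6R,7R)-6-ArD-7-[(tert-butyldimethylsilyloxy)methyl]-1,5-dioxaspiro[2.4]heptane | C1[C@@]2(O1)CO[C@@H](c3cc(OC)c4c(c3)[C@H](CO[Si](C)(C)C(C)(C)C)[C@H](c3ccc(OCc5ccccc5)c(OC)c3)O4)[C@H]2CO[Si](C)(C)C(C)(C)C | intermediate
39 | (4-benzyloxy-3-methoxyphenyl)magnesium bromide | COc1cc([Mg]Br)ccc1OCc1ccccc1 | intermediate (not isolated)
40 | (3S,4R,5R)-5-ArD-3-(4-benzyloxy-3-methoxybenzyl)-4-[(tert-butyldimethylsilyloxy)methyl]tetrahydrofuran-3-ol | COc1cc(C[C@@]2(O)CO[C@@H](c3cc(OC)c4c(c3)[C@H](CO[Si](C)(C)C(C)(C)C)[C@H](c3ccc(OCc5ccccc5)c(OC)c3)O4)[C@H]2CO[Si](C)(C)C(C)(C)C)ccc1OCc1ccccc1 | intermediate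
41 | (3S,4R,5R)-3-(4-benzyloxy-3-methoxybenzyl)-5-[(2R,3R)-2-(4-benzyloxy-3-methoxyphenyl)-3-(hydroxymethyl)-7-methoxy-2,3-dihydrobenzofuran-5-yl]-4-(hydroxymethyl)tetrahydrofuran-3-ol | COc1cc(C[C@@]2(O)CO[C@@H](c3cc(OC)c4c(c3)[C@H](CO)[C@H](c3ccc(OCc5ccccc5)c(OC)c3)O4)[C@H]2CO)ccc1OCc1ccccc1 | intermediate
42 | (3S,4R,5R)-3-(4-hydroxy-3-methoxybenzyl)-5-[(2R,3R)-2-(4-hydroxy-3-methoxyphenyl)-3-(hydroxymethyl)-7-methoxy-2,3-dihydrobenzofuran-5-yl]-4-(hydroxymethyl)tetrahydrofuran-3-ol | COc1cc(C[C@@]2(O)CO[C@@H](c3cc(OC)c4c(c3)[C@H](CO)[C@H](c3ccc(O)c(OC)c3)O4)[C@H]2CO)ccc1O | target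

**Step count and risks**

Total step count: 25 (alkyne branch: steps 5 and 6; imide branch: step 14). Longest linear sequence: 22 steps (steps 1–4, 7–13 and 15–25).

Steps most likely to fail:

1. Step 9 (Proposed new method). The tetrasubstituted, aromatic C2'=C3' bond may be hydrogenated slowly or with poor facial selectivity. Fallback with known chemistry, from 18:
   - Heterogeneous syn hydrogenation (H2, 60 bar, Rh/Al2O3, EtOAc, 50 °C) gives the racemic cis ester F1.
   - i-Bu2AlH gives the racemic cis alcohol F2.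
   - Esterification with (S)-2-methoxy-2-phenylacetic acid (DCC, DMAP) gives two diastereomeric esters that are separated by chromatography; the wanted one is the (2R,3R) O-methylmandelate F3.
   - Reductive cleavage of F3 with i-Bu2AlH at −78 °C returns alcohol 20, where the route is rejoined.

2. Step 15. The ester side chain of the imide can compete for magnesium, so the anti or facial selectivity may drop, and the adduct may revert by retro-aldol cleavage. Fallback in which C2 is set by ketone hydrogenation and C3 by alkylation, from 24: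
   - Addition of LiCH2CO2Me gives hydroxy ester F4 as a mixture of carbinol epimers.
   - Dess–Martin periodinane gives β-keto ester F5.
   - Noyori hydrogenation (RuCl2[(S)-BINAP], H2, MeOH) gives the (3R)-hydroxy ester F6.
   - Fráter–Seebach alkylation of its dianion (LiN(i-Pr)2, 2.2 equiv; BrCH2CO2t-Bu) enters anti to the alkoxide and gives diester F7.
   - LiBH4 reduces only the methyl ester, giving diol F8.
   - TBSCl and imidazole silylate the primary alcohol to give F9.
   - NaH (cat.) in THF closes the lactone with loss of tert-butoxide and gives 33, where the route is rejoined.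

3. Step 7. The 2-arylfuran chromophore absorbs strongly at 254 nm and may be consumed by competing photoreactions, or the ketene may dimerise before it meets the ynol ether. Fallback that makes the same ketene without light, from 7:
   - Silver-promoted Wolff rearrangement in aqueous dioxane (AgO2CPh, Et3N; Arndt–Eistert homologation) gives the furylacetic acid F10.
   - (COCl)2 gives the acid chloride F11.
   - Slow addition of Et3N to F11 and 12 in toluene at 80 °C gives ketene 13 by dehydrochlorination, which runs through cyclobutenone 14 and the same electrocyclic cascade to phenol 17, where the route is rejoined.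

Further compounds
F1 | step 9 | methyl (2RS,3SR)-2-(4-benzyloxy-3-methoxyphenyl)-7-methoxy-5-(triisopropylsilyloxy)-2,3-dihydrobenzofuran-3-carboxylate (racemic cis ester; one enantiomer drawn) | CC(C)[Si](C(C)C)(C(C)C)Oc1cc(OC)c2c(c1)[C@H](C(=O)OC)[C@H](c1ccc(OCc3ccccc3)c(OC)c1)O2
F2 | step 9 | [(2RS,3RS)-2-(4-benzyloxy-3-methoxyphenyl)-7-methoxy-5-(triisopropylsilyloxy)-2,3-dihydrobenzofuran-3-yl]methanol (racemic cis alcohol; one enantiomer drawn) | CC(C)[Si](C(C)C)(C(C)C)Oc1cc(OC)c2c(c1)[C@H](CO)[C@H](c1ccc(OCc3ccccc3)c(OC)c1)O2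
F3 | step 9 | [(2R,3R)-2-(4-benzyloxy-3-methoxyphenyl)-7-methoxy-5-(triisopropylsilyloxy)-2,3-dihydrobenzofuran-3-yl]methyl (S)-2-methoxy-2-phenylacetate | CC(C)[Si](C(C)C)(C(C)C)Oc1cc(OC)c2c(c1)[C@H](COC(=O)[C@@H](OC)c1ccccc1)[C@H](c1ccc(OCc3ccccc3)c(OC)c1)O2
F4 | step 15 | methyl 3-ArD-3-hydroxypropanoate (mixture of carbinol epimers) | OC(CC(=O)OC)c1cc(OC)c2c(c1)[C@H](CO[Si](C)(C)C(C)(C)C)[C@H](c1ccc(OCc3ccccc3)c(OC)c1)O2
F5 | step 15 | methyl 3-ArD-3-oxopropanoate | COC(=O)CC(=O)c1cc(OC)c2c(c1)[C@H](CO[Si](C)(C)C(C)(C)C)[C@H](c1ccc(OCc3ccccc3)c(OC)c1)O2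
F6 | step 15 | methyl (3R)-3-ArD-3-hydroxypropanoate | O[C@@H](c3cc(OC)c4c(c3)[C@H](CO[Si](C)(C)C(C)(C)C)[C@H](c3ccc(OCc5ccccc5)c(OC)c3)O4)CC(=O)OC
F7 | step 15 | 4-tert-butyl 1-methyl (2S)-2-[(R)-ArD(hydroxy)methyl]butanedioate | O[C@@H](c3cc(OC)c4c(c3)[C@H](CO[Si](C)(C)C(C)(C)C)[C@H](c3ccc(OCc5ccccc5)c(OC)c3)O4)[C@H](CC(=O)OC(C)(C)C)C(=O)OC
F8 | step 15 | tert-butyl (3R,4R)-4-ArD-4-hydroxy-3-(hydroxymethyl)butanoate | O[C@@H](c3cc(OC)c4c(c3)[C@H](CO[Si](C)(C)C(C)(C)C)[C@H](c3ccc(OCc5ccccc5)c(OC)c3)O4)[C@H](CC(=O)OC(C)(C)C)CO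
F9 | step 15 | tert-butyl (3R,4R)-4-ArD-3-[(tert-butyldimethylsilyloxy)methyl]-4-hydroxybutanoate | O[C@@H](c3cc(OC)c4c(c3)[C@H](CO[Si](C)(C)C(C)(C)C)[C@H](c3ccc(OCc5ccccc5)c(OC)c3)O4)[C@H](CC(=O)OC(C)(C)C)CO[Si](C)(C)C(C)(C)C
F10 | step 7 | 2-[5-(4-benzyloxy-3-methoxyphenyl)-4-(methoxycarbonyl)furan-3-yl]acetic acid | COC(=O)c1c(CC(=O)O)coc1-c1ccc(OCc2ccccc2)c(OC)c1
F11 | step 7 | methyl 2-(4-benzyloxy-3-methoxyphenyl)-4-(2-chloro-2-oxoethyl)furan-3-carboxylate | COC(=O)c1c(CC(=O)Cl)coc1-c1ccc(OCc2ccccc2)c(OC)c1
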